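The dihydrofuran ring is cut at O1–C7a and C2–C3. An enantiopure p-tolylsulfinyl group on the future C7a of an ethylarene does three jobs in one flask: it directs lithiation of the benzylic carbon (future C3), relays its chirality to C3 while the carbanion adds to a benzaldehyde (future C2 and O1), and finally leaves C7a when the alkoxide closes the ring. The step exploits the ortho relationship, on the benzene ring of the benzofuran, between the oxygen-bearing C7a and C3a carrying the methyl-substituted C3, and the trans preference of the C2 aryl and C3 methyl groups. The erythro diol on C5 follows from (S)-lactate by acylation and chelation-controlled reduction.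

Key step: step 5

Remark: atom labels O1, C2, C3, C3a, C5, C7 and C7a are those of the 2,3-dihydro-1-benzofuran core of the target; the sense of 1,4-induction established for lithiated (S)-2-(p-tolylsulfinyl)ethylbenzene with carbonyl electrophiles is assumed to hold for the 4-bromo-6-methoxy analogue 8.

Step 1
Reactants: 1 4-bromo-2-methoxy-6-methylaniline
Product: 3 5-bromo-2-iodo-1-methoxy-3-methylbenzene, via arenediazonium tosylate 2 (not isolated)
Conditions: p-TsOH·H2O, NaNO2, KI, MeCN/H2O, 10 → 25 °C
Reagents that add atoms: potassium iodide, [K+].[I-]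
Why: Sandmeyer-type iodination, in which diazotisation of the aniline and displacement of dinitrogen by iodide (no copper needed) place iodine on the carbon flanked by OMe and CH3 while the aryl bromide is untouched.

Step 2
Reactants: 3 5-bromo-2-iodo-1-methoxy-3-methylbenzene; 4 (1R,2S,5R)-(−)-menthyl (S)-p-toluenesulfinate
Product: 6 (S)-5-bromo-1-methoxy-3-methyl-2-(p-tolylsulfinyl)benzene, via arylmagnesium chloride 5 (not isolated)
Conditions: iPrMgCl·LiCl, THF, −40 °C; then added to 4 in THF, −40 → 0 °C; aq. NH4Cl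
Reagents that add atoms: none
Why: Iodine–magnesium exchange is far faster than bromine–magnesium exchange at −40 °C, and the Andersen synthesis (substitution at sulfur with inversion) then sets the sulfur stereocenter as S from the S-configured sulfinate 4.

Step 3
Reactants: 6 (S)-5-bromo-1-methoxy-3-methyl-2-(p-tolylsulfinyl)benzene
Product: 8 (S)-5-bromo-1-ethyl-3-methoxy-2-(p-tolylsulfinyl)benzene, via benzyllithium 7 (not isolated)
Conditions: LiN(iPr)2 (LDA), THF, −78 °C; MeI, −78 °C
Reagents that add atoms: iodomethane, CI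
Why: Lateral lithiation of the ortho methyl group, assisted by coordination of lithium to the sulfinyl oxygen, followed by SN2 methylation gives the ethyl group, and the sulfur stereocenter is untouched.

Step 4
Reactants: 9 3-hydroxy-4,5-dimethoxybenzaldehyde
Product: 10 3,4-dimethoxy-5-(triisopropylsilyloxy)benzaldehyde
Conditions: iPr3SiCl, imidazole, DMF, 25 °C
Reagents that add atoms: chlorotriisopropylsilane, CC(C)[Si](Cl)(C(C)C)C(C)C
Why: Imidazole-promoted silylation of the phenol gives a bulky TIPS ether that should resist the alkoxide of step 5 and is later cleaved by fluoride.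

Step 5
Reactants: 8 (S)-5-bromo-1-ethyl-3-methoxy-2-(p-tolylsulfinyl)benzene; 10 3,4-dimethoxy-5-(triisopropylsilyloxy)benzaldehyde
Product: 13 (2S,3S)-5-bromo-2-[3,4-dimethoxy-5-(triisopropylsilyloxy)phenyl]-7-methoxy-3-methyl-2,3-dihydro-1-benzofuran, via chelated benzyllithium 11 (not isolated), via lithium alkoxide 12 (not isolated)
Conditions: LiN(iPr)2 (LDA), THF, −78 °C; 10, −78 °C; then DMPU, −78 → 40 °C; aq. NH4Cl
Reagents that add atoms: none
Why: Proposed new method: sulfinyl-directed benzylic lithiation of 8 gives the O–Li-chelated benzyllithium 11, which adds to aldehyde 10 to form C2–C3, and the resulting alkoxide 12 then displaces the sulfinyl group at the ipso carbon C7a by addition–elimination (SNAr), forming O1–C7a and expelling p-toluenesulfenate. The closest known reaction type is the anionic–anionic tandem of 2-(p-tolylsulfinyl)alkylbenzene carbanions with imines, in which the amide nitrogen displaces the sulfinyl group to give indolines; here oxygen takes the place of nitrogen. The dihydrofuran ring closes in a 5-exo-trig mode through a Meisenheimer adduct at C7a. C3 is set by 1,4-induction from the (S)-sulfinyl sulfur (the aldehyde enters on the lithium-bearing face, with the methyl group turned away from sulfur), which should give 3S. C2 is set by the preference for the trans ring, since the epimeric alkoxides can interconvert by retro-addition and the one that places aryl and methyl on opposite faces should close faster, giving 2S. The step needs benzylic instead of ring lithiation, which chelation of the base to the sulfinyl oxygen at −78 °C should secure, and ring closure instead of simple protonation, which the DMPU-promoted warming stage should secure.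

Step 6
Reactants: 14 ethyl (S)-lactate
Product: 15 (S)-2-hydroxy-N-methoxy-N-methylpropanamide
Conditions: MeNH(OMe)·HCl, iPrMgCl, THF, −20 → 0 °C
Reagents that add atoms: N,O-dimethylhydroxylamine hydrochloride, CNOC.Cl
Why: Weinreb amide formation by aminolysis of the ester with the chloromagnesium amide, under which the lactate stereocenter is not enolised.

Step 7
Reactants: 15 (S)-2-hydroxy-N-methoxy-N-methylpropanamide
Product: 16 (S)-2-(tert-butyldimethylsilyloxy)-N-methoxy-N-methylpropanamide
Conditions: tBuMe2SiCl, imidazole, DMF, 25 °C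
Reagents that add atoms: tert-butylchlorodimethylsilane, CC(C)(C)[Si](C)(C)Cl
Why: Imidazole-promoted silylation masks the secondary alcohol against the aryllithium of step 8 without touching the stereocenter.

Step 8
Reactants: 13 (2S,3S)-5-bromo-2-[3,4-dimethoxy-5-(triisopropylsilyloxy)phenyl]-7-methoxy-3-methyl-2,3-dihydro-1-benzofuran; 16 (S)-2-(tert-butyldimethylsilyloxy)-N-methoxy-N-methylpropanamide
Product: 18 (S)-2-(tert-butyldimethylsilyloxy)-1-{(2S,3S)-2-[3,4-dimethoxy-5-(triisopropylsilyloxy)phenyl]-7-methoxy-3-methyl-2,3-dihydro-1-benzofuran-5-yl}propan-1-one, via aryllithium 17 (not isolated)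
Conditions: n-BuLi, THF, −78 °C; 16, −78 → −20 °C; aq. NH4Cl
Reagents that add atoms: none
Why: Bromine–lithium exchange followed by the Weinreb ketone synthesis, in which the chelated tetrahedral adduct stops at the ketone stage and the α-stereocenter, not enolised at low temperature, is retained.

Step 9
Reactants: 18 (S)-2-(tert-butyldimethylsilyloxy)-1-{(2S,3S)-2-[3,4-dimethoxy-5-(triisopropylsilyloxy)phenyl]-7-methoxy-3-methyl-2,3-dihydro-1-benzofuran-5-yl}propan-1-one
Product: 19 (S)-2-hydroxy-1-[(2S,3S)-2-(3-hydroxy-4,5-dimethoxyphenyl)-7-methoxy-3-methyl-2,3-dihydro-1-benzofuran-5-yl]propan-1-one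
Conditions: Bu4NF, AcOH, THF, 0 → 25 °C
Reagents that add atoms: none
Why: Fluoride-mediated desilylation cleaves the aryl TIPS and alkyl TBS ethers, and the acetic acid buffer should keep the α-hydroxy ketone from enolising.

Step 10
Reactants: 19 (S)-2-hydroxy-1-[(2S,3S)-2-(3-hydroxy-4,5-dimethoxyphenyl)-7-methoxy-3-methyl-2,3-dihydro-1-benzofuran-5-yl]propan-1-one
Product: 20 (1R,2S)-1-[(2S,3S)-2-(3-hydroxy-4,5-dimethoxyphenyl)-7-methoxy-3-methyl-2,3-dihydro-1-benzofuran-5-yl]propane-1,2-diol
Conditions: Zn(BH4)2, Et2O/THF, −20 → 0 °C; aq. NH4Cl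
Reagents that add atoms: none
Why: Chelation-controlled hydride reduction (Cram chelate model), in which zinc bridges the carbonyl and α-hydroxyl oxygens and hydride is delivered to the face bearing the α-hydrogen, which should give the anti diol with 1R configuration next to the 2S center.

Compound list
1 | 4-bromo-2-methoxy-6-methylaniline | COc1cc(Br)cc(C)c1N | starting material
2 | 4-bromo-2-methoxy-6-methylbenzenediazonium p-toluenesulfonate | COc1cc(Br)cc(C)c1[N+]#N.Cc1ccc(cc1)S(=O)(=O)[O-] | intermediate
3 | 5-bromo-2-iodo-1-methoxy-3-methylbenzene | COc1cc(Br)cc(C)c1I | intermediate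
4 | (1R,2S,5R)-(−)-menthyl (S)-p-toluenesulfinate | CC(C)[C@@H]1CC[C@@H](C)C[C@H]1O[S@](=O)c1ccc(C)cc1 | starting material
5 | (4-bromo-2-methoxy-6-methylphenyl)magnesium chloride | COc1cc(Br)cc(C)c1[Mg]Cl | intermediate
6 | (S)-5-bromo-1-methoxy-3-methyl-2-(p-tolylsulfinyl)benzene | Cc1ccc(cc1)[S@](=O)c1c(C)cc(Br)cc1OC | intermediate
7 | [5-bromo-3-methoxy-2-((S)-p-tolylsulfinyl)benzyl]lithium | [Li]Cc1cc(Br)cc(OC)c1[S@@](=O)c1ccc(C)cc1 | intermediate
8 | (S)-5-bromo-1-ethyl-3-methoxy-2-(p-tolylsulfinyl)benzene | Cc1ccc(cc1)[S@](=O)c1c(CC)cc(Br)cc1OC | intermediate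
9 | 3-hydroxy-4,5-dimethoxybenzaldehyde | COc1cc(C=O)cc(O)c1OC | starting material
10 | 3,4-dimethoxy-5-(triisopropylsilyloxy)benzaldehyde | COc1cc(C=O)cc(O[Si](C(C)C)(C(C)C)C(C)C)c1OC | intermediate
11 | {1-[5-bromo-3-methoxy-2-((S)-p-tolylsulfinyl)phenyl]ethyl}lithium, held by O–Li chelation (configuration at the lithiated carbon not specified) | CC([Li])c1cc(Br)cc(OC)c1[S@@](=O)c1ccc(C)cc1 | intermediate
12 | lithium (1S,2S)-2-[5-bromo-3-methoxy-2-((S)-p-tolylsulfinyl)phenyl]-1-[3,4-dimethoxy-5-(triisopropylsilyloxy)phenyl]propan-1-olate | [Li]O[C@H](c1cc(OC)c(OC)c(O[Si](C(C)C)(C(C)C)C(C)C)c1)[C@@H](C)c1cc(Br)cc(OC)c1[S@@](=O)c1ccc(C)cc1 | intermediate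
13 | (2S,3S)-5-bromo-2-[3,4-dimethoxy-5-(triisopropylsilyloxy)phenyl]-7-methoxy-3-methyl-2,3-dihydro-1-benzofuran (trans) | COc1cc([C@H]2Oc3c(OC)cc(Br)cc3[C@@H]2C)cc(O[Si](C(C)C)(C(C)C)C(C)C)c1OC | intermediate
14 | ethyl (S)-lactate | CCOC(=O)[C@H](C)O | starting material
15 | (S)-2-hydroxy-N-methoxy-N-methylpropanamide | C[C@H](O)C(=O)N(C)OC | intermediate
16 | (S)-2-(tert-butyldimethylsilyloxy)-N-methoxy-N-methylpropanamide | C[C@H](O[Si](C)(C)C(C)(C)C)C(=O)N(C)OC | intermediate
17 | {(2S,3S)-2-[3,4-dimethoxy-5-(triisopropylsilyloxy)phenyl]-7-methoxy-3-methyl-2,3-dihydro-1-benzofuran-5-yl}lithium | COc1cc([C@H]2Oc3c(OC)cc([Li])cc3[C@@H]2C)cc(O[Si](C(C)C)(C(C)C)C(C)C)c1OC | intermediate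
18 | (S)-2-(tert-butyldimethylsilyloxy)-1-{(2S,3S)-2-[3,4-dimethoxy-5-(triisopropylsilyloxy)phenyl]-7-methoxy-3-methyl-2,3-dihydro-1-benzofuran-5-yl}propan-1-one | COc1cc([C@H]2Oc3c(OC)cc(C(=O)[C@H](C)O[Si](C)(C)C(C)(C)C)cc3[C@@H]2C)cc(O[Si](C(C)C)(C(C)C)C(C)C)c1OC | intermediate
19 | (S)-2-hydroxy-1-[(2S,3S)-2-(3-hydroxy-4,5-dimethoxyphenyl)-7-methoxy-3-methyl-2,3-dihydro-1-benzofuran-5-yl]propan-1-one | COc1cc([C@H]2Oc3c(OC)cc(C(=O)[C@H](C)O)cc3[C@@H]2C)cc(O)c1OC | intermediate
20 | (1R,2S)-1-[(2S,3S)-2-(3-hydroxy-4,5-dimethoxyphenyl)-7-methoxy-3-methyl-2,3-dihydro-1-benzofuran-5-yl]propane-1,2-diol | COc1cc([C@H]2Oc3c(OC)cc([C@@H](O)[C@H](C)O)cc3[C@@H]2C)cc(O)c1OC | target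

Total step count: 10 steps.
Longest linear sequence: 7 steps (steps 1, 2, 3, 5, 8, 9 and 10).

Steps most likely to fail

Step 5 (labelled step). The lithium alkoxide may fail to displace the sulfinyl group, stalling at the open-chain adduct or reverting by retro-addition on warming. Facial selectivity at the aldehyde carbon may be poor, and the ortho methoxy group may disturb the chelate that relays chirality from sulfur to C3. The fallback uses known chemistry only; it sets out from sulfoxide 8 and aldehyde 10 and comes back at bromide 13. Only the addition is run (LiN(iPr)2, THF, −78 °C, then 10, quench at −78 °C with aq. NH4Cl). After chromatographic removal of the carbinol epimer this should give (1S,2S)-2-[5-bromo-3-methoxy-2-((S)-p-tolylsulfinyl)phenyl]-1-[3,4-dimethoxy-5-(triisopropylsilyloxy)phenyl]propan-1-ol F1. Sulfoxide–magnesium exchange (excess iPrMgCl·LiCl, THF, −50 °C, the first equivalent taking the hydroxyl proton) and an iodine quench would replace the sulfinyl group by iodine, giving (1S,2S)-2-(5-bromo-2-iodo-3-methoxyphenyl)-1-[3,4-dimethoxy-5-(triisopropylsilyloxy)phenyl]propan-1-ol F2. Intramolecular Ullmann etherification (CuI, 1,10-phenanthroline, Cs2CO3, toluene, 100 °C), in which the iodide should react ahead of the bromide, then closes O1–C7a and delivers 13.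

Step 10. Incomplete chelation, for example through competing coordination of zinc by the phenoxide, may erode facial selectivity and give the threo diol alongside the target. The fallback sets out from bromide 13 and comes back at target 20. Aryllithium 17 (n-BuLi, THF, −78 °C) is added to commercial (S)-2-(tert-butyldimethylsilyloxy)propanal under Felkin–Anh control (non-chelating silyl ether, Et2O/THF, −78 °C). This forms the aryl–carbinol bond and the carbinol center together and should favour the anti adduct (1R,2S)-2-(tert-butyldimethylsilyloxy)-1-{(2S,3S)-2-[3,4-dimethoxy-5-(triisopropylsilyloxy)phenyl]-7-methoxy-3-methyl-2,3-dihydro-1-benzofuran-5-yl}propan-1-ol F3. Bu4NF in THF then removes both silyl groups to give 20.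

Step 3. Deprotonation may compete at the ring CH between bromine and methoxy, and the product may be methylated a second time. The fallback sets out from iodide 3 and comes back at sulfoxide 8. Radical benzylic bromination (N-bromosuccinimide, AIBN, PhCF3, 80 °C) gives 5-bromo-1-(bromomethyl)-2-iodo-3-methoxybenzene F4. Copper-catalysed coupling with MeMgBr (catalytic Li2CuCl4, THF, −30 °C) gives 5-bromo-1-ethyl-2-iodo-3-methoxybenzene F5. Iodine–magnesium exchange and Andersen sulfinylation with 4, exactly as in step 2, then give 8 with the ethyl group already in place.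

Further compounds
F1 | step 5 | (1S,2S)-2-[5-bromo-3-methoxy-2-((S)-p-tolylsulfinyl)phenyl]-1-[3,4-dimethoxy-5-(triisopropylsilyloxy)phenyl]propan-1-ol | O[C@H](c1cc(OC)c(OC)c(O[Si](C(C)C)(C(C)C)C(C)C)c1)[C@@H](C)c1cc(Br)cc(OC)c1[S@@](=O)c1ccc(C)cc1
F2 | step 5 | (1S,2S)-2-(5-bromo-2-iodo-3-methoxyphenyl)-1-[3,4-dimethoxy-5-(triisopropylsilyloxy)phenyl]propan-1-ol | O[C@H](c1cc(OC)c(OC)c(O[Si](C(C)C)(C(C)C)C(C)C)c1)[C@@H](C)c1cc(Br)cc(OC)c1I
F3 | step 10 | (1R,2S)-2-(tert-butyldimethylsilyloxy)-1-{(2S,3S)-2-[3,4-dimethoxy-5-(triisopropylsilyloxy)phenyl]-7-methoxy-3-methyl-2,3-dihydro-1-benzofuran-5-yl}propan-1-ol | COc1cc([C@H]2Oc3c(OC)cc([C@@H](O)[C@H](C)O[Si](C)(C)C(C)(C)C)cc3[C@@H]2C)cc(O[Si](C(C)C)(C(C)C)C(C)C)c1OC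
F4 | step 3 | 5-bromo-1-(bromomethyl)-2-iodo-3-methoxybenzene | COc1cc(Br)cc(CBr)c1I
F5 | step 3 | 5-bromo-1-ethyl-2-iodo-3-methoxybenzene | CCc1cc(Br)cc(OC)c1I
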